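The runs are simulated from invented constants; scatter was added.

Late times are what is asked of this flask, so start from the late part of its summer run, which is the same flask followed so far.

- summer: substrate 3 M (in portions, 4); gas 200 mM (held); the very flask that is asked about, followed so far; portions every 12 min
- flask: substrate 3.0 M (in portions, 4); gas 200 mM (held); time 8.0 h; the portions of substrate follow each other after 12 min, the first at the start

summer run (percent of the substrate charged)

| time / h | product / % | substrate / % |
|---|---|---|
| 0.167 | 0 | 24.6 |
| 0.500 | 0.1 | 74.1 |
| 0.833 | 1.6 | 98.0 |
| 1.33 | 4.4 | 95.9 |
| 2.00 | 6.5 | 92.9 |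
| 2.50 | 9.2 | 91.1 |
| 3.00 | 10.8 | 89.2 |

(readings scatter by 0.3 percentage points)

- at the start none of the gas is in solution

- amount of product in the flask at 8.0 h, in percent of the substrate charged
- amount of substrate in the flask at 8.0 h, in percent of the substrate charged
- concentration of reagent at 8.0 h, in M

Once the portions are in, the substrate readings of the summer run go from 98.0 % at 0.833 h to 89.2 % at 3.00 h. You can replace that curve by its mean, one fractional loss per hour, 0.0434 /h, which is a pseudo-first-order view. Multiply it by the wait from 0.833 h to 8.0 h and you have the decay number, 0.311: how many mean lifetimes of substrate that wait holds.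

My reckoning then puts substrate at 8.0 h at 71.8 %. I take product as the complement, 28.2 %; the two summer readings sum to 100.0 % at 3.00 h.

Was one number enough? A straight line through the same two readings gives 68.9 %, so the shape of the curve costs 2.9 percentage points, against a scatter of 0.3 points. For reagent it is not enough: the decay number has no term for it. If reagent is the gas taken up, I commit to less than 200 mM.

The forecast gives 30.5 % product, 69.5 % substrate and 0.007 M reagent, that last value “the least certain”.

At 8.0 h the flask gives 29.1 % product, 70.9 % substrate and 0.156 M reagent, which is less than saturation.

    gas ⇌ reagent, rate k1*(csat - [reagent]) (kL = 2.30 /h)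
    substrate + reagent ⇌ product (K = 64.0 /M, k = 0.310 /M/h)

Read back from this flask, the decay number is 0.324 against the reckoned 0.311. For the neighbouring flask left until 20 h, the same mean gives 0.832, so substrate 42.6 %. That flask holds 40.3 % substrate and 59.7 % product.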